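**Strategy.** Ring C is read as the cyclic aryl enol ether of a 1,3-diketone: C2 and C4 are the two carbonyl carbons, O1 is the enol oxygen of C2, and C8a lies ortho to the acyl-bearing C4a of ring A. Disconnecting C2–C3 and O1–C8a therefore leads to a 2-bromoaryl methyl ketone and 3,4-dimethoxybenzoyl chloride. In one flask, Claisen C-acylation forms C2–C3 and copper-catalysed enolate O-arylation forms O1–C8a, giving the fully oxygenated flavone (C6–OH masked as benzyl ether). Copper hydride asymmetric conjugate reduction then sets C2 as S, and hydrogenolysis frees the C6 phenol.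

Key step: step 3

Remark: positions are numbered as in chroman-4-one (O1, C2, C3, C4, C4a, C5 to C8, C8a; ring A = benzo ring, ring B = dimethoxyphenyl ring, ring C = pyranone ring). The target SMILES is read as the 2S enantiomer.

Step 1
Reactants: 1 4-bromo-2,6-dimethoxyphenol; 2 benzyl bromide
Product: 3 2-(benzyloxy)-5-bromo-1,3-dimethoxybenzene
Conditions: K2CO3, DMF, 60 °C
Reagents that add atoms: benzyl bromide, BrCc1ccccc1
Why: Williamson O-alkylation of the phenoxide (SN2 at the benzylic carbon) should be clean because the phenol is the only acidic site; no stereocenter is formed.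

Step 2
Reactants: 3 2-(benzyloxy)-5-bromo-1,3-dimethoxybenzene; 4 acetyl chloride
Product: 5 1-[3-(benzyloxy)-6-bromo-2,4-dimethoxyphenyl]ethan-1-one
Conditions: AcCl (1.2 equiv), SnCl4 (1.2 equiv), CH2Cl2, −20 → 0 °C
Reagents that add atoms: acetyl chloride, CC(=O)Cl
Why: Friedel–Crafts acylation in which the two free ring positions of 3 are equivalent by symmetry, each ortho to one methoxy group and para to the other, so a single regioisomer is expected, the mild Lewis acid at low temperature being chosen to spare the benzyl ether.

Step 3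
Reactants: 5 1-[3-(benzyloxy)-6-bromo-2,4-dimethoxyphenyl]ethan-1-one; 6 3,4-dimethoxybenzoyl chloride
Product: 8 6-(benzyloxy)-2-(3,4-dimethoxyphenyl)-5,7-dimethoxy-4H-chromen-4-one, via bromoaryl 1,3-diketone 7 (not isolated)
Conditions: LiN(SiMe3)2 (2.2 equiv), THF, −78 °C; 6, −78 → 20 °C; then CuI (10 mol %), 1,10-phenanthroline (20 mol %), DMF, 100 °C
Reagents that add atoms: 3,4-dimethoxybenzoyl chloride, COc1ccc(C(=O)Cl)cc1OC
Why: The kinetic lithium enolate of 5 is C-acylated by 6 (Claisen-type acylation, forming C2–C3), and the second equivalent of LiN(SiMe3)2 stores the product as the chelated lithium enolate of 7. On heating with CuI and 1,10-phenanthroline the C8a–Br bond, flanked by the acyl group on C4a, is substituted by the enolate oxygen on C2 (forming O1–C8a) through an aryl copper intermediate; the closest known reaction type is the copper-catalysed intramolecular Ullmann O-arylation of 2-haloaryl 1,3-dicarbonyl compounds to chromones. Ring C closes as a six-membered ring by attack of the enolate oxygen on the ring carbon C8a, an exo substitution at an sp2 carbon that ends in C–O reductive elimination. No stereocenter is created, C2 leaving the step as a prochiral sp2 carbon. The step needs C- over O-acylation, which the lithium enolate in THF at low temperature should secure, and O- over C-arylation, which is secured because attack through C3 could only close a four-membered ring, the same constraint leaving the oxygen on C2 as the only one able to reach C8a.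

Step 4
Reactants: 8 6-(benzyloxy)-2-(3,4-dimethoxyphenyl)-5,7-dimethoxy-4H-chromen-4-one; 9 diethoxy(methyl)silane
Product: 11 (2S)-6-(benzyloxy)-2-(3,4-dimethoxyphenyl)-5,7-dimethoxy-2,3-dihydro-4H-chromen-4-one, via silyl enol ether 10 (not isolated)
Conditions: Cu(OAc)2·H2O (5 mol %), (S)-DTBM-SEGPHOS (5.5 mol %), (EtO)2MeSiH (3 equiv), toluene, 0 → 20 °C; then 1 M HCl, THF, 0 °C
Reagents that add atoms: none
Why: Copper hydride asymmetric conjugate reduction of the chromone enone, in which the bisphosphine-ligated CuH delivers hydride to the Re face of C2 under control of the chiral ligand to set 2S (the antipodal ligand being taken if the facial sense proves opposite), the copper enolate is trapped as silyl enol ether 10, and acidic work-up releases the ketone without touching C2.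

Step 5
Reactants: 11 (2S)-6-(benzyloxy)-2-(3,4-dimethoxyphenyl)-5,7-dimethoxy-2,3-dihydro-4H-chromen-4-one
Product: 12 (2S)-2-(3,4-dimethoxyphenyl)-6-hydroxy-5,7-dimethoxy-2,3-dihydro-4H-chromen-4-one
Conditions: H2 (1 atm), 10% Pd/C, EtOAc, 20 °C
Reagents that add atoms: none
Why: Hydrogenolysis of the benzyl aryl ether over Pd/C under neutral conditions should free the C6 phenol without epimerising the base-sensitive C2 center or reducing the aryl ketone.

**Compound list**

1 | 4-bromo-2,6-dimethoxyphenol | COc1cc(Br)cc(OC)c1O | starting material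
2 | benzyl bromide | BrCc1ccccc1 | starting material
3 | 2-(benzyloxy)-5-bromo-1,3-dimethoxybenzene | COc1cc(Br)cc(OC)c1OCc1ccccc1 | intermediate
4 | acetyl chloride | CC(=O)Cl | starting material
5 | 1-[3-(benzyloxy)-6-bromo-2,4-dimethoxyphenyl]ethan-1-one | CC(=O)c1c(Br)cc(OC)c(OCc2ccccc2)c1OC | intermediate
6 | 3,4-dimethoxybenzoyl chloride | COc1ccc(C(=O)Cl)cc1OC | starting material
7 | 1-[3-(benzyloxy)-6-bromo-2,4-dimethoxyphenyl]-3-(3,4-dimethoxyphenyl)propane-1,3-dione (present in the flask as its lithium enolate) | COc1ccc(C(=O)CC(=O)c2c(Br)cc(OC)c(OCc3ccccc3)c2OC)cc1OC | intermediate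
8 | 6-(benzyloxy)-2-(3,4-dimethoxyphenyl)-5,7-dimethoxy-4H-chromen-4-one | COc1ccc(C2=CC(=O)c3c(cc(OC)c(OCc4ccccc4)c3OC)O2)cc1OC | intermediate
9 | diethoxy(methyl)silane | CCO[SiH](C)OCC | starting material
10 | (2S)-6-(benzyloxy)-4-{[diethoxy(methyl)silyl]oxy}-2-(3,4-dimethoxyphenyl)-5,7-dimethoxy-2H-chromene | COc1ccc([C@@H]2C=C(O[Si](C)(OCC)OCC)c3c(cc(OC)c(OCc4ccccc4)c3OC)O2)cc1OC | intermediate
11 | (2S)-6-(benzyloxy)-2-(3,4-dimethoxyphenyl)-5,7-dimethoxy-2,3-dihydro-4H-chromen-4-one | COc1ccc([C@@H]2CC(=O)c3c(cc(OC)c(OCc4ccccc4)c3OC)O2)cc1OC | intermediate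
12 | (2S)-2-(3,4-dimethoxyphenyl)-6-hydroxy-5,7-dimethoxy-2,3-dihydro-4H-chromen-4-one | COc1ccc([C@@H]2CC(=O)c3c(cc(OC)c(O)c3OC)O2)cc1OC | target

**Step count.** Total: 5 steps. Longest linear sequence: 5 steps (1 → 3 → 5 → 8 → 11 → 12).

**Steps most likely to fail**

Step 4. The electron-rich flavone is a vinylogous ester carrying an aryl group on the β-carbon, so hydride transfer from CuH may be slow, and facial discrimination at C2 may be poor. The fallback sets out from 8 and replaces conjugate reduction by full asymmetric hydrogenation: [Ru(cod)(2-methylallyl)2] with a chiral N-heterocyclic carbene ligand (from its imidazolinium salt and KOt-Bu) under H2 pressure in toluene should reduce both C2=C3 and C4=O to (2S,4S)-6-(benzyloxy)-2-(3,4-dimethoxyphenyl)-5,7-dimethoxy-3,4-dihydro-2H-chromen-4-ol F1, the cis alcohol. Oxidation of the C4 alcohol with Dess–Martin periodinane (CH2Cl2, NaHCO3, 0 °C), which leaves C2 untouched, comes back to the route at 11.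

Step 3. Activation of the electron-rich, doubly ortho-substituted C8a–Br bond by copper may be sluggish, and competing O-acylation or acyl scrambling of the enolate may erode the one-pot sequence. The fallback sets out from 5 and separates the two bond formations with other reagents: Claisen condensation with methyl 3,4-dimethoxybenzoate (NaH, THF, reflux) and isolation of diketone 7, then enolate O-arylation catalysed by zerovalent palladium (Pd2(dba)3, t-BuXPhos, K3PO4, toluene, 100 °C), coming back to the route at 8. This fallback adds no compound beyond 7 (entry F0).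

Step 2. The Lewis acid may cleave the benzyl ether, which sits between two chelating methoxy groups, before acylation of the hindered position is complete. The fallback sets out from 1 and carries the phenol through the acylation as an ester: acetylation (Ac2O, pyridine) gives 4-bromo-2,6-dimethoxyphenyl acetate F2; Friedel–Crafts acylation (AcCl, TiCl4, CH2Cl2, 0 °C) gives 3-acetyl-4-bromo-2,6-dimethoxyphenyl acetate F3; methanolysis (K2CO3, MeOH, 20 °C) gives 1-(6-bromo-3-hydroxy-2,4-dimethoxyphenyl)ethan-1-one F4; benzylation with 2 (K2CO3, DMF) comes back to the route at 5.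

**Further compounds**

F1 | step 4 | (2S,4S)-6-(benzyloxy)-2-(3,4-dimethoxyphenyl)-5,7-dimethoxy-3,4-dihydro-2H-chromen-4-ol | COc1ccc([C@@H]2C[C@H](O)c3c(cc(OC)c(OCc4ccccc4)c3OC)O2)cc1OC
F0 | step 3 | none | none
F2 | step 2 | 4-bromo-2,6-dimethoxyphenyl acetate | COc1cc(Br)cc(OC)c1OC(C)=O
F3 | step 2 | 3-acetyl-4-bromo-2,6-dimethoxyphenyl acetate | CC(=O)Oc1c(OC)cc(Br)c(C(C)=O)c1OC
F4 | step 2 | 1-(6-bromo-3-hydroxy-2,4-dimethoxyphenyl)ethan-1-one | CC(=O)c1c(Br)cc(OC)c(O)c1OC
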